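**Retrosynthetic overview**

1. Target 21 ⇐ its C7 methyl ester 20 ⇐ bromo-ether 19: a Boord-type β-elimination unmasks both the C16=C17 alkene and the 11β-OH; the 2β-OH comes from exo-face hydroboration of the Δ1 alkene of 16.
2. The 11β-oxygen comes from 1,5-hydrogen transfer to a C16 alkoxy radical (bromohydrin 14 ⇐ 16-norketone 13 ⇐ lactone 11).
3. Key disconnection C10–C20: Still [2,3]-Wittig rearrangement of the 2α-O-CH2SnBu3 ether 8 sets the quaternary C10 with C20 on the α face; the 19,20-δ-lactone closes in the same step.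
4. 8 ⇐ iso-lactone 6 ⇐ gibberellic acid 1 (allylic lactone transposition C10→C2, MOM protection, 13-deoxygenation).
5. Ring order: rings A–D and seven of the ten stereocentres are carried through from 1 (C10, C11 and C2 are set under substrate control); the γ-lactone is transposed and opened; the δ-lactone is the only permanent ring built (step 6); a temporary 11,16-oxolane is closed (step 9) and reopened (step 12).

Assumption: gibberellane numbering is used (the target is the 2β,3β,11β-trihydroxy 19,20-lactone 7-acid), and fermentation-grade gibberellic acid (GA3) is taken as the commercial chiral starting material.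

**Route**

Step 1
Reactants: 1 gibberellic acid (GA3)
Product: 3 iso-GA3 methyl ester (19,2α-lactone with Δ1(10) alkene), via GA3 methyl ester 2 (not isolated)
Conditions: K2CO3 (1.5 equiv), MeI (1.2 equiv), DMF, 20 °C; then H2O (DMF–H2O 1:1, pH ca. 10), 20 °C
Reagents that add atoms: iodomethane (CI)
Why: SN2 O-methylation of the carboxylate, then the base-induced allylic lactone transposition of GA3 esters (formal 1,3-acyloxy shift from C10 to C2); the α-disposed C19 carboxyl can only re-close on the α face of C2, and no other stereocentre is touched.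

Step 2
Reactants: 3 iso-GA3 methyl ester
Product: 4 3-O-methoxymethyl iso-GA3 methyl ester
Conditions: MOMCl (1.5 equiv), i-Pr2NEt (3 equiv), CH2Cl2, 0 → 20 °C
Reagents that add atoms: chloromethyl methyl ether (COCCl)
Why: Acetal ether formation at the secondary 3β-OH (the bridgehead tertiary 13-OH is much slower); MOM is used because, unlike a silyl group, it cannot migrate to O-2 under the later KH step.

Step 3
Reactants: 4 3-O-methoxymethyl iso-GA3 methyl ester
Product: 5 13-O-(methoxyoxalyl) derivative of 4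
Conditions: ClCOCO2Me (3 equiv), DMAP (1 equiv), pyridine, CH2Cl2, 20 °C
Reagents that add atoms: methyl chlorooxoacetate (COC(=O)C(Cl)=O)
Why: DMAP-catalysed acylation of the only free hydroxyl gives the tertiary methyl oxalate that activates this bridgehead alcohol for tin hydride deoxygenation.

Step 4
Reactants: 5 13-O-(methoxyoxalyl) derivative
Product: 6 3-O-methoxymethyl iso-GA7 methyl ester (13-deoxy)
Conditions: Bu3SnH (2 equiv), AIBN (0.2 equiv), toluene, 110 °C
Reagents that add atoms: none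
Why: Barton–McCombie-type radical deoxygenation of a tertiary oxalate, with precedent at the 13-OH of GA3 esters; the bridgehead C13 radical can only take up hydrogen with the configuration fixed by the bicycle.

Step 5
Reactants: 6 3-O-methoxymethyl iso-GA7 methyl ester
Product: 8 2α-[(tributylstannyl)methoxy] 19-acid 7-methyl ester, via potassium hydroxy carboxylate 7 (not isolated)
Conditions: KOH (1.05 equiv), THF–H2O, 20 °C; evaporate, azeotrope with toluene; KH (1.5 equiv), 18-crown-6 (0.2 equiv), Bu3SnCH2I (1.3 equiv), THF, 0 → 20 °C; aq. KH2PO4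
Reagents that add atoms: potassium hydroxide ([K+].[OH-]); tributyl(iodomethyl)stannane (CCCC[Sn](CCCC)(CCCC)CI)
Why: Saponification of the strained allylic γ-lactone frees the 2α-hydroxyl; keeping C19 as the carboxylate blocks re-lactonisation, so Williamson etherification occurs at the only hydroxyl while the hindered C7 methyl ester survives.

Step 6
Reactants: 8 2α-[(tributylstannyl)methoxy] 19-acid 7-methyl ester
Product: 11 3-O-MOM-1,2-didehydro-GA37 methyl ester (19,20-lactone), via dilithium alkoxide carboxylate 9 (not isolated), via hydroxy acid 10 (not isolated)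
Conditions: n-BuLi (2.3 equiv), THF, −78 → −20 °C; 1 M HCl to pH 2.5, EtOAc, 20 °C; TsOH·H2O (0.05 equiv), CH2Cl2, 20 °C
Reagents that add atoms: n-butyllithium ([Li]CCCC)
Why: Key step: Sn–Li exchange triggers the Still variant of the [2,3]-Wittig rearrangement, suprafacial across C2–C1=C10, so C20 arrives on the α face of C10 (the face of the 2α-oxygen, itself fixed by C19), creating the quaternary centre and the Δ1 alkene; on acidification the 20-hydroxy-19-acid closes to the δ-lactone as GA15-type hydroxy acids do.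

Step 7
Reactants: 11 3-O-MOM-1,2-didehydro-GA37 methyl ester
Product: 13 16-oxo-17-nor derivative of 11, via 16,17-diol 12 (not isolated)
Conditions: OsO4 (0.02 equiv), NaIO4 (2.5 equiv), 2,6-lutidine (2 equiv), dioxane–H2O 3:1, 20 °C
Reagents that add atoms: sodium periodate ([Na+].[O-]I(=O)(=O)=O)
Why: Lemieux–Johnson cleavage; the exocyclic Δ16 alkene reacts far faster than Δ1, which is flanked by quaternary C10 and the axial 3β-OMOM and screened from below by the lactone bridge (as in selective norketone formation from GA3 esters).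

Step 8
Reactants: 13 16-oxo-17-nor derivative
Product: 14 16-(bromomethyl)-16-hydroxy derivative (OH endo, on the ring D face that carries the C9–C11–C12 bridge)
Conditions: CH2Br2 (3 equiv), n-BuLi (2.5 equiv, added last), THF, −78 °C; AcOH (3 equiv) at −78 °C
Reagents that add atoms: dibromomethane (BrCBr)
Why: In situ bromomethyllithium adds 1,2 to the only ketone (hindered ester and lactone are slower) from the exo face, because the endo face is blocked by the axial 11β-H; the new hydroxyl therefore sits endo, directly under C11, and the cold acid quench prevents closure to the spiro-epoxide.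

Step 9
Reactants: 14 16-(bromomethyl)-16-hydroxy derivative
Product: 16 17-bromo-11β,16-epoxy derivative, via 16-hypoiodite 15 (not isolated)
Conditions: PhI(OAc)2 (1.5 equiv), I2 (1.0 equiv), cyclohexane–CH2Cl2 4:1, hν (100 W incandescent lamp), 10 °C
Reagents that add atoms: iodine (II)
Why: Hypoiodite reaction (Suárez conditions): the C16 alkoxy radical abstracts the 1,3-diaxial 11β-H (1,5-hydrogen transfer) and the same oxygen captures the oxidised C11, so the oxolane can only close on the β face and the C11 stereocentre is set by the ring.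

Step 10
Reactants: 16 17-bromo-11β,16-epoxy derivative
Product: 18 2β-hydroxy-3β-(methoxymethoxy) bromo-ether, via 2β-borane 17 (not isolated)
Conditions: BH3·THF (2 equiv), THF, 0 → 20 °C; then 30% H2O2, 3 M aq. NaOAc, 0 → 20 °C
Reagents that add atoms: borane–tetrahydrofuran complex (B.C1CCOC1); hydrogen peroxide (OO)
Why: Hydroboration–oxidation: syn H–B addition from the exo (β) face because the α face of C1–C2 lies over the lactone bridge, with boron at C2 (C1 is neopentyl and the allylic C–O bond polarises the alkene); oxidation with retention gives the 2β-OH cis to the 3β-oxygen.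

Step 11
Reactants: 18 2β-hydroxy-3β-(methoxymethoxy) bromo-ether
Product: 19 2β,3β-dihydroxy bromo-ether
Conditions: conc. HCl (0.2 equiv), MeOH, 45 °C
Reagents that add atoms: none
Why: Acid-catalysed transacetalisation removes the MOM group; it is done while C16/C17 is still masked, since a free 11β-OH beside the Δ16 alkene would cyclise back to the ether under acid.

Step 12
Reactants: 19 2β,3β-dihydroxy bromo-ether
Product: 20 methyl ester of the target
Conditions: Zn dust (activated, 10 equiv), EtOH, 78 °C; aq. NaHCO3 work-up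
Reagents that add atoms: none
Why: Boord-type reductive β-elimination: Zn inserts into the C17–Br bond and the β-alkoxide leaves, regenerating the exocyclic C16=C17 alkene regiospecifically and releasing the 11β-OH with its configuration intact.

Step 13
Reactants: 20 methyl ester of the target
Product: 21 target acid (CNP0302900.3)
Conditions: NaSCH2CH2CH3 (5 equiv), HMPA, 20 °C; then aq. H3PO4 to pH 3, EtOAc
Reagents that add atoms: none
Why: SN2 demethylation of the hindered C7 methyl ester by thiolate (the usual non-hydrolytic ester cleavage in gibberellin chemistry) avoids hydroxide, so there is no retro-aldol epimerisation at C3 and the neopentyl lactone is untouched.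

**Compound list**

1 | gibberellic acid (GA3) | C=C1C[C@]23C[C@@]1(O)CC[C@H]2[C@]12OC(=O)[C@](C)([C@@H](O)C=C1)[C@H]2[C@@H]3C(=O)O | starting material
2 | GA3 methyl ester | C=C1C[C@]23C[C@@]1(O)CC[C@H]2[C@]12OC(=O)[C@](C)([C@@H](O)C=C1)[C@H]2[C@@H]3C(=O)OC | intermediate
3 | iso-GA3 methyl ester (3β,13-dihydroxy, Δ1(10),Δ16, 19,2α-lactone) | C=C1C[C@]23C[C@@]1(O)CC[C@H]2C2=C[C@H]4OC(=O)[C@](C)([C@H]4O)[C@H]2[C@@H]3C(=O)OC | intermediate
4 | 3-O-methoxymethyl iso-GA3 methyl ester | C=C1C[C@]23C[C@@]1(O)CC[C@H]2C2=C[C@H]4OC(=O)[C@](C)([C@H]4OCOC)[C@H]2[C@@H]3C(=O)OC | intermediate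
5 | 13-O-(methoxyoxalyl) derivative of 4 | C=C1C[C@]23C[C@@]1(OC(=O)C(=O)OC)CC[C@H]2C2=C[C@H]4OC(=O)[C@](C)([C@H]4OCOC)[C@H]2[C@@H]3C(=O)OC | intermediate
6 | 3-O-methoxymethyl iso-GA7 methyl ester (13-deoxy) | C=C1C[C@]23C[C@H]1CC[C@H]2C2=C[C@H]4OC(=O)[C@](C)([C@H]4OCOC)[C@H]2[C@@H]3C(=O)OC | intermediate
7 | potassium 2α-hydroxy-3β-(methoxymethoxy)-7-methoxycarbonyl-20-norgibberella-1(10),16-dien-19-oate | C=C1C[C@]23C[C@H]1CC[C@H]2C2=C[C@@H](O)[C@H](OCOC)[C@@](C)(C(=O)[O-])[C@H]2[C@@H]3C(=O)OC.[K+] | intermediate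
8 | 3β-(methoxymethoxy)-7-methoxycarbonyl-2α-[(tributylstannyl)methoxy]-20-norgibberella-1(10),16-dien-19-oic acid | C=C1C[C@]23C[C@H]1CC[C@H]2C2=C[C@@H](OC[Sn](CCCC)(CCCC)CCCC)[C@H](OCOC)[C@@](C)(C(=O)O)[C@H]2[C@@H]3C(=O)OC | intermediate
9 | dilithium salt of 10 (20-alkoxide, 19-carboxylate) | C=C1C[C@]23C[C@H]1CC[C@H]2[C@]2(C[O-])C=C[C@H](OCOC)[C@@](C)(C(=O)[O-])[C@H]2[C@@H]3C(=O)OC.[Li+].[Li+] | intermediate
10 | 20-hydroxy-3β-(methoxymethoxy)-7-methoxycarbonylgibberella-1,16-dien-19-oic acid | C=C1C[C@]23C[C@H]1CC[C@H]2[C@]2(CO)C=C[C@H](OCOC)[C@@](C)(C(=O)O)[C@H]2[C@@H]3C(=O)OC | intermediate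
11 | 3-O-MOM-1,2-didehydro-GA37 methyl ester (Δ1,Δ16, 19,20-lactone) | C=C1C[C@]23C[C@H]1CC[C@H]2[C@]12COC(=O)[C@](C)([C@@H](OCOC)C=C1)[C@H]2[C@@H]3C(=O)OC | intermediate
12 | 16,17-diol of 11 (16-OH exo) | OC[C@@]1(O)C[C@]23C[C@H]1CC[C@H]2[C@]12COC(=O)[C@](C)([C@@H](OCOC)C=C1)[C@H]2[C@@H]3C(=O)OC | intermediate
13 | 16-oxo-17-nor derivative of 11 | O=C1C[C@]23C[C@H]1CC[C@H]2[C@]12COC(=O)[C@](C)([C@@H](OCOC)C=C1)[C@H]2[C@@H]3C(=O)OC | intermediate
14 | 16-(bromomethyl)-16-hydroxy derivative (OH endo) | BrC[C@]1(O)C[C@]23C[C@H]1CC[C@H]2[C@]12COC(=O)[C@](C)([C@@H](OCOC)C=C1)[C@H]2[C@@H]3C(=O)OC | intermediate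
15 | 16-hypoiodite of 14 | BrC[C@]1(OI)C[C@]23C[C@H]1CC[C@H]2[C@]12COC(=O)[C@](C)([C@@H](OCOC)C=C1)[C@H]2[C@@H]3C(=O)OC | intermediate
16 | 17-bromo-11β,16-epoxy-3β-(methoxymethoxy)-Δ1 lactone methyl ester | BrC[C@]1(O4)C[C@]23C[C@H]1C[C@H]4[C@H]2[C@]12COC(=O)[C@](C)([C@@H](OCOC)C=C1)[C@H]2[C@@H]3C(=O)OC | intermediate
17 | 2β-boryl (BH2) adduct of 16 | BrC[C@]1(O4)C[C@]23C[C@H]1C[C@H]4[C@H]2[C@]12COC(=O)[C@](C)([C@@H](OCOC)[C@@H](B)C1)[C@H]2[C@@H]3C(=O)OC | intermediate
18 | 17-bromo-11β,16-epoxy-2β-hydroxy-3β-(methoxymethoxy) lactone methyl ester | BrC[C@]1(O4)C[C@]23C[C@H]1C[C@H]4[C@H]2[C@]12COC(=O)[C@](C)([C@@H](OCOC)[C@@H](O)C1)[C@H]2[C@@H]3C(=O)OC | intermediate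
19 | 17-bromo-11β,16-epoxy-2β,3β-dihydroxy lactone methyl ester | BrC[C@]1(O4)C[C@]23C[C@H]1C[C@H]4[C@H]2[C@]12COC(=O)[C@](C)([C@@H](O)[C@@H](O)C1)[C@H]2[C@@H]3C(=O)OC | intermediate
20 | methyl 2β,3β,11β-trihydroxygibberell-16-en-7-oate 19,20-lactone | C=C1C[C@]23C[C@H]1C[C@H](O)[C@H]2[C@]12COC(=O)[C@](C)([C@@H](O)[C@@H](O)C1)[C@H]2[C@@H]3C(=O)OC | intermediate
21 | 2β,3β,11β-trihydroxygibberell-16-en-7-oic acid 19,20-lactone (CNP0302900.3) | C=C1C[C@]23C[C@H]1C[C@H](O)[C@H]2[C@]12COC(=O)[C@](C)([C@@H](O)[C@@H](O)C1)[C@H]2[C@@H]3C(=O)O | target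

**Totals and risks**

Total step count: 13. Longest linear sequence: 13 steps (fully linear from 1).

Steps most likely to fail:

Step 6 (Still [2,3]-Wittig). The lithiated ether must rearrange onto a fully substituted alkene carbon faster than n-BuLi attacks the C7 ester or the carbanion attacks the carboxylate. The fallback sets out from hydroxy carboxylate 7 and returns at lactone 11, replacing the [2,3] shift by a [3,3] shift plus one-carbon excision. Methylation of 7 (MeI, DMF) gives the hydroxy diester F1. Acylation with benzyloxyacetyl chloride (pyridine, DMAP) gives the 2α-(benzyloxy)acetate F2. Ireland–Claisen rearrangement (KN(SiMe3)2, Me3SiCl, THF, −78 → 60 °C, then aqueous acid) delivers the two-carbon unit to the α face of C10 and gives the α-benzyloxy acid F3. Oxidative decarboxylation with Pb(OAc)4 (benzene, 80 °C) and aqueous acid work-up gives the C20 aldehyde F4. NaBH4 in MeOH reduces the aldehyde, and the resulting alkoxide closes onto the C19 methyl ester to give 11.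

Step 9 (remote oxidation of C11). The strained tertiary cyclopentyloxy radical may undergo β-scission, or electrophilic iodine may attack the Δ1 alkene. The fallback sets out from norketone 13 and returns at bromo-ether 16, using a non-radical oxygen insertion. KHSO5 (as 2KHSO5·KHSO4·K2SO4) with NaHCO3 in CH3CN–H2O converts the ketone into the C16 dioxirane F5, whose endo oxygen inserts into the adjacent 11β C–H bond with retention to give the 11β-hydroxy norketone F6. Methylenation (Zn, CH2Br2, TiCl4, THF) gives the 11β-hydroxy Δ16 alkene F7. Bromoetherification with N-bromosuccinimide (CH2Cl2, 0 °C) closes the 11β-oxygen onto C16 and gives 16.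

Step 10 (hydroboration of Δ1). The alkene is hindered on both faces, and boron could go to C1 or the reaction could stall. The fallback sets out from 16 and returns at diol 19, using enolate oxidation instead of alkene hydration. HCl (cat.) in MeOH removes the MOM group to give the allylic alcohol F8. MnO2 (CH2Cl2) gives the enone F9. Conjugate reduction with KB(s-Bu)3H (THF, −78 °C) gives the enolate F10 (K+ counterion), which is trapped in the same flask with racemic 2-(phenylsulfonyl)-3-phenyloxaziridine from the open β face and, after aqueous NH4Cl work-up, gives the 2β-hydroxy 3-ketone F11. A second treatment with KB(s-Bu)3H (−78 °C) delivers hydride equatorially to C3 and gives the axial 3β-alcohol 19.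

**Further compounds**

F1 | step 6 | dimethyl 2α-hydroxy-3β-(methoxymethoxy)-20-norgibberella-1(10),16-diene-7,19-dioate | C=C1C[C@]23C[C@H]1CC[C@H]2C2=C[C@@H](O)[C@H](OCOC)[C@@](C)(C(=O)OC)[C@H]2[C@@H]3C(=O)OC
F2 | step 6 | 2α-O-(benzyloxy)acetate of F1 | C=C1C[C@]23C[C@H]1CC[C@H]2C2=C[C@@H](OC(=O)COCc4ccccc4)[C@H](OCOC)[C@@](C)(C(=O)OC)[C@H]2[C@@H]3C(=O)OC
F3 | step 6 | 10α-[(benzyloxy)(carboxy)methyl] Δ1 diester (Ireland–Claisen acid) | C=C1C[C@]23C[C@H]1CC[C@H]2[C@]2(C(OCc4ccccc4)C(=O)O)C=C[C@H](OCOC)[C@@](C)(C(=O)OC)[C@H]2[C@@H]3C(=O)OC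
F4 | step 6 | dimethyl 3β-(methoxymethoxy)-20-oxogibberella-1,16-diene-7,19-dioate (C20 aldehyde) | C=C1C[C@]23C[C@H]1CC[C@H]2[C@]2(C=O)C=C[C@H](OCOC)[C@@](C)(C(=O)OC)[C@H]2[C@@H]3C(=O)OC
F5 | step 9 | C16 spiro-dioxirane of 13 | O1OC12C[C@]34C[C@H]2CC[C@H]3[C@]23COC(=O)[C@](C)([C@@H](OCOC)C=C2)[C@H]3[C@@H]4C(=O)OC
F6 | step 9 | 11β-hydroxy-16-oxo-17-nor derivative of 11 | O=C1C[C@]23C[C@H]1C[C@H](O)[C@H]2[C@]12COC(=O)[C@](C)([C@@H](OCOC)C=C1)[C@H]2[C@@H]3C(=O)OC
F7 | step 9 | 11β-hydroxy derivative of 11 (Δ1,Δ16) | C=C1C[C@]23C[C@H]1C[C@H](O)[C@H]2[C@]12COC(=O)[C@](C)([C@@H](OCOC)C=C1)[C@H]2[C@@H]3C(=O)OC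
F8 | step 10 | 17-bromo-11β,16-epoxy-3β-hydroxy-Δ1 lactone methyl ester | BrC[C@]1(O4)C[C@]23C[C@H]1C[C@H]4[C@H]2[C@]12COC(=O)[C@](C)([C@@H](O)C=C1)[C@H]2[C@@H]3C(=O)OC
F9 | step 10 | 17-bromo-11β,16-epoxy-3-oxo-Δ1 lactone methyl ester | BrC[C@]1(O4)C[C@]23C[C@H]1C[C@H]4[C@H]2[C@]12COC(=O)[C@](C)(C(=O)C=C1)[C@H]2[C@@H]3C(=O)OC
F10 | step 10 | potassium Δ2-enolate of the 3-ketone | BrC[C@]1(O4)C[C@]23C[C@H]1C[C@H]4[C@H]2[C@]12COC(=O)[C@](C)(C([O-])=CC1)[C@H]2[C@@H]3C(=O)OC.[K+]
F11 | step 10 | 17-bromo-11β,16-epoxy-2β-hydroxy-3-oxo lactone methyl ester | BrC[C@]1(O4)C[C@]23C[C@H]1C[C@H]4[C@H]2[C@]12COC(=O)[C@](C)(C(=O)[C@@H](O)C1)[C@H]2[C@@H]3C(=O)OC
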